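**Assumption:** Stenosporic acid has no stereocentre, so no enantiocontrol is needed. The sp3 centres in 3–5 and 11–13 are racemic and are erased on aromatisation.

## Retrosynthetic overview
1. 19 comes from the doubly benzyl-protected depside 18 by hydrogenolysis. Cutting the aryl ester C–O bond of 18 gives A-ring acid 9 and B-ring phenol 16.
2. 9 derives from methyl divarate 6 (4-O-methylation, 2-O-benzylation, saponification). 16 derives from methyl olivetolate 14 (saponification, benzyl esterification).
3. Each resorcylate (6, 14) comes from a dihydroresorcylate (4, 12) by bromination–dehydrobromination.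
4. Each dihydroresorcylate comes from an enone (1 or 10) and dimethyl malonate 2. An intermolecular Michael addition forms the key C–C bond, and a Claisen (Dieckmann-type) closure follows in the same flask.
5. Ring order: the A ring (propyl) and B ring (pentyl) are built de novo in parallel, aromatised, and joined last.

## Route

Step 1
Reactants: 1 (E)-hept-3-en-2-one; 2 dimethyl malonate
Product: 4 methyl 2-hydroxy-4-oxo-6-propylcyclohex-2-ene-1-carboxylate (racemic enol form of the 2,4-dione), via Michael adduct 3 (not isolated)
Conditions: NaOMe (1.1 equiv), 2 (1.1 equiv), MeOH, rt then reflux 3 h; cold aq HCl to pH 3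
Reagents that add atoms: none
Why: The soft sodium malonate adds 1,4 to the enone (intermolecular Michael addition), then the methyl-ketone enolate of 3 closes onto one ester (Claisen/Dieckmann-type condensation), driven by the stabilised β-dicarbonyl enolate, and the racemic sp3 centres are erased in step 2.

Step 2
Reactants: 4 methyl 2-hydroxy-4-oxo-6-propylcyclohex-2-ene-1-carboxylate
Product: 6 methyl 2,4-dihydroxy-6-propylbenzoate (methyl divarate), via 3-bromo enol-dione 5 (not isolated)
Conditions: Br2 (1.0 equiv) in DMF, 0 °C, then 80 °C, 12 h; aqueous work-up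
Reagents that add atoms: bromine, BrBr (its Br sits only in intermediate 5 and leaves again as HBr)
Why: In this bromination–dehydrobromination aromatisation the enolised 1,3-dione takes up one Br at 0 °C, then loses HBr and tautomerises on warming, driven by aromaticity, while 80 °C is too low for bromide-induced ester cleavage and decarboxylation.

Step 3
Reactants: 6 methyl 2,4-dihydroxy-6-propylbenzoate
Product: 7 methyl 2-hydroxy-4-methoxy-6-propylbenzoate (methyl divaricatinate)
Conditions: MeI (1.05 equiv), K2CO3 (1.1 equiv), acetone, reflux, 6 h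
Reagents that add atoms: iodomethane, CI
Why: In this Williamson ether synthesis the 2-OH is hydrogen-bonded to the ester carbonyl and hindered, so one equivalent of MeI with a weak base alkylates only the more acidic, free 4-OH.

Step 4
Reactants: 7 methyl 2-hydroxy-4-methoxy-6-propylbenzoate
Product: 8 methyl 2-(benzyloxy)-4-methoxy-6-propylbenzoate
Conditions: BnBr (1.3 equiv), K2CO3 (2 equiv), DMF, 60 °C, 12 h
Reagents that add atoms: benzyl bromide, BrCc1ccccc1
Why: Williamson benzylation under forcing conditions alkylates the remaining chelated phenol, so it cannot compete as a nucleophile in the later esterification.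

Step 5
Reactants: 8 methyl 2-(benzyloxy)-4-methoxy-6-propylbenzoate
Product: 9 2-(benzyloxy)-4-methoxy-6-propylbenzoic acid
Conditions: KOH (10 equiv), DMSO/H2O 4:1, 100 °C, 8 h; cold 2 M HCl
Reagents that add atoms: potassium hydroxide, [K+].[OH-]
Why: Saponification (BAc2) of the di-ortho-substituted ester succeeds with poorly solvated hydroxide in hot aqueous DMSO, and the aryl methyl and benzyl ethers are inert to base.

Step 6
Reactants: 10 (E)-non-3-en-2-one; 2 dimethyl malonate
Product: 12 methyl 2-hydroxy-4-oxo-6-pentylcyclohex-2-ene-1-carboxylate (racemic enol form of the 2,4-dione), via Michael adduct 11 (not isolated)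
Conditions: NaOMe (1.1 equiv), 2 (1.1 equiv), MeOH, rt then reflux 3 h; cold aq HCl to pH 3
Reagents that add atoms: none
Why: This is the same intermolecular Michael addition and in-flask Claisen/Dieckmann-type closure as in step 1, and the racemic sp3 centres are erased in step 7.

Step 7
Reactants: 12 methyl 2-hydroxy-4-oxo-6-pentylcyclohex-2-ene-1-carboxylate
Product: 14 methyl 2,4-dihydroxy-6-pentylbenzoate (methyl olivetolate), via 3-bromo enol-dione 13 (not isolated)
Conditions: Br2 (1.0 equiv) in DMF, 0 °C, then 80 °C, 12 h; aqueous work-up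
Reagents that add atoms: bromine, BrBr (its Br sits only in intermediate 13 and leaves again as HBr)
Why: This is the same bromination–dehydrobromination aromatisation as in step 2, with aromaticity as the driving force.

Step 8
Reactants: 14 methyl 2,4-dihydroxy-6-pentylbenzoate
Product: 15 2,4-dihydroxy-6-pentylbenzoic acid (olivetolic acid)
Conditions: aq KOH (4 M, 10 equiv), Ar, reflux, 10 h; 0 °C, 2 M HCl to pH 2, extract cold
Reagents that add atoms: potassium hydroxide, [K+].[OH-]
Why: During this saponification the product is held as its carboxylate/phenoxide salt, which resists the ipso-protonation that decarboxylation needs, and cold acidification releases the acid intact.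

Step 9
Reactants: 15 2,4-dihydroxy-6-pentylbenzoic acid
Product: 16 benzyl 2,4-dihydroxy-6-pentylbenzoate (benzyl olivetolate)
Conditions: KHCO3 (1.2 equiv), BnBr (1.05 equiv), DMF, rt to 40 °C, 12 h
Reagents that add atoms: benzyl bromide, BrCc1ccccc1
Why: In this SN2 carboxylate alkylation KHCO3 deprotonates only the CO2H and not the phenols, so BnBr gives the benzyl ester chemoselectively.

Step 10
Reactants: 9 2-(benzyloxy)-4-methoxy-6-propylbenzoic acid; 16 benzyl 2,4-dihydroxy-6-pentylbenzoate
Product: 18 benzyl 4-{[2-(benzyloxy)-4-methoxy-6-propylbenzoyl]oxy}-2-hydroxy-6-pentylbenzoate, via mixed trifluoroacetic anhydride 17 (not isolated)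
Conditions: (CF3CO)2O (4 equiv), dry toluene, rt, 6 h; aq NaHCO3 work-up
Reagents that add atoms: trifluoroacetic anhydride, O=C(OC(=O)C(F)(F)F)C(F)(F)F (its CF3CO group sits only in intermediate 17)
Why: In this mixed-anhydride esterification the electron-rich hindered acid forms an acylium-like donor 17 that acylates the free 4-OH of 16, because the 2-OH is deactivated by chelation to the ester carbonyl and any aryl trifluoroacetate is cleaved by bicarbonate.

Step 11
Reactants: 18 benzyl 4-{[2-(benzyloxy)-4-methoxy-6-propylbenzoyl]oxy}-2-hydroxy-6-pentylbenzoate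
Product: 19 stenosporic acid
Conditions: H2 (1 atm), 10% Pd/C, EtOAc, rt, 3 h
Reagents that add atoms: none
Why: Catalytic hydrogenolysis cleaves both benzylic C–O bonds (ester and ether) under neutral conditions that leave the depside ester, the methyl ether and the arenes untouched.

## Compound list
1 | (E)-hept-3-en-2-one | CCC/C=C/C(C)=O | starting material
2 | dimethyl malonate | COC(=O)CC(=O)OC | starting material
3 | dimethyl 2-(2-oxoheptan-4-yl)propanedioate (racemic, not isolated) | CCCC(CC(C)=O)C(C(=O)OC)C(=O)OC | intermediate
4 | methyl 2-hydroxy-4-oxo-6-propylcyclohex-2-ene-1-carboxylate (racemic) | CCCC1CC(=O)C=C(O)C1C(=O)OC | intermediate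
5 | methyl 3-bromo-2-hydroxy-4-oxo-6-propylcyclohex-2-ene-1-carboxylate (racemic, not isolated) | CCCC1CC(=O)C(Br)=C(O)C1C(=O)OC | intermediate
6 | methyl 2,4-dihydroxy-6-propylbenzoate | CCCc1cc(O)cc(O)c1C(=O)OC | intermediate
7 | methyl 2-hydroxy-4-methoxy-6-propylbenzoate | CCCc1cc(OC)cc(O)c1C(=O)OC | intermediate
8 | methyl 2-(benzyloxy)-4-methoxy-6-propylbenzoate | CCCc1cc(OC)cc(OCc2ccccc2)c1C(=O)OC | intermediate
9 | 2-(benzyloxy)-4-methoxy-6-propylbenzoic acid | CCCc1cc(OC)cc(OCc2ccccc2)c1C(=O)O | intermediate
10 | (E)-non-3-en-2-one | CCCCC/C=C/C(C)=O | starting material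
11 | dimethyl 2-(2-oxononan-4-yl)propanedioate (racemic, not isolated) | CCCCCC(CC(C)=O)C(C(=O)OC)C(=O)OC | intermediate
12 | methyl 2-hydroxy-4-oxo-6-pentylcyclohex-2-ene-1-carboxylate (racemic) | CCCCCC1CC(=O)C=C(O)C1C(=O)OC | intermediate
13 | methyl 3-bromo-2-hydroxy-4-oxo-6-pentylcyclohex-2-ene-1-carboxylate (racemic, not isolated) | CCCCCC1CC(=O)C(Br)=C(O)C1C(=O)OC | intermediate
14 | methyl 2,4-dihydroxy-6-pentylbenzoate | CCCCCc1cc(O)cc(O)c1C(=O)OC | intermediate
15 | 2,4-dihydroxy-6-pentylbenzoic acid | CCCCCc1cc(O)cc(O)c1C(=O)O | intermediate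
16 | benzyl 2,4-dihydroxy-6-pentylbenzoate | CCCCCc1cc(O)cc(O)c1C(=O)OCc1ccccc1 | intermediate
17 | 2-(benzyloxy)-4-methoxy-6-propylbenzoic trifluoroacetic anhydride (not isolated) | CCCc1cc(OC)cc(OCc2ccccc2)c1C(=O)OC(=O)C(F)(F)F | intermediate
18 | benzyl 4-{[2-(benzyloxy)-4-methoxy-6-propylbenzoyl]oxy}-2-hydroxy-6-pentylbenzoate | CCCCCc1cc(OC(=O)c2c(OCc3ccccc3)cc(OC)cc2CCC)cc(O)c1C(=O)OCc1ccccc1 | intermediate
19 | stenosporic acid (achiral) | CCCCCc1cc(OC(=O)c2c(O)cc(OC)cc2CCC)cc(O)c1C(=O)O | target

## Summary
Total step count: 11.
Longest linear sequence: 7 (steps 1–5, 10, 11). The B-ring branch (steps 6–9) is run in parallel.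

## Three steps most likely to fail

**Step 2 (one-pot aromatisation).** The risks are over-bromination of the very electron-rich product and partial ester loss. The fallback sets out from 4 and comes back at 6. It replaces the stoichiometrically delicate single bromination with deliberate exhaustive bromination. Treating 4 with Br2 (3.1 equiv) in AcOH at rt aromatises the ring and fills both free ring positions. This gives crystalline methyl 3,5-dibromo-2,4-dihydroxy-6-propylbenzoate F1. Reductive debromination of this compound (H2, Pd/C, NaOAc, MeOH, rt) then gives 6.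

**Step 8 (hydrolysis of the free-phenol ester).** The bis-phenoxide reacts sluggishly, and the acid may decarboxylate on isolation. The fallback sets out from 14 and comes back at 15. It is a protect–hydrolyse–deprotect sequence:
- Both phenols are benzylated (BnBr 2.5 equiv, K2CO3, DMF, 60 °C) to give methyl 2,4-bis(benzyloxy)-6-pentylbenzoate F2.
- The now neutral ester is saponified (KOH, DMSO/H2O, 100 °C) to the decarboxylation-resistant 2,4-bis(benzyloxy)-6-pentylbenzoic acid F3.
- Neutral hydrogenolysis at room temperature (H2, Pd/C, EtOAc) releases 15 without heat or acid.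

**Step 10 (depside coupling).** The acidic TFAA/TFA medium may cause C-acylation of the B ring or erode the 2-O-benzyl ether, and the acid is hindered. The fallback sets out from 7, uses 16 from the main route, and comes back at 19. It drops the phenol protection and uses neutral carbodiimide activation:
- 7 is saponified (KOH, DMSO/H2O, 90 °C, cold HCl) to 2-hydroxy-4-methoxy-6-propylbenzoic acid (divaricatinic acid) F4.
- F4 is condensed with 16 using DCC (1.1 equiv) in dry toluene at rt. This gives benzyl 2-hydroxy-4-[(2-hydroxy-4-methoxy-6-propylbenzoyl)oxy]-6-pentylbenzoate (benzyl stenosporate) F5.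
- Hydrogenolysis (H2, Pd/C, EtOAc) gives 19.

## Further compounds
F1 | step 2 | methyl 3,5-dibromo-2,4-dihydroxy-6-propylbenzoate | CCCc1c(Br)c(O)c(Br)c(O)c1C(=O)OC
F2 | step 8 | methyl 2,4-bis(benzyloxy)-6-pentylbenzoate | CCCCCc1cc(OCc2ccccc2)cc(OCc2ccccc2)c1C(=O)OC
F3 | step 8 | 2,4-bis(benzyloxy)-6-pentylbenzoic acid | CCCCCc1cc(OCc2ccccc2)cc(OCc2ccccc2)c1C(=O)O
F4 | step 10 | 2-hydroxy-4-methoxy-6-propylbenzoic acid (divaricatinic acid) | CCCc1cc(OC)cc(O)c1C(=O)O
F5 | step 10 | benzyl 2-hydroxy-4-[(2-hydroxy-4-methoxy-6-propylbenzoyl)oxy]-6-pentylbenzoate (benzyl stenosporate) | CCCCCc1cc(OC(=O)c2c(O)cc(OC)cc2CCC)cc(O)c1C(=O)OCc1ccccc1
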